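**Retrosynthetic overview**

1. Target ⇒ C5 angelate ester (mixed-anhydride acylation) and the C1–C2 bond: a dithiane acyl anion carrying C3–C4 (C4 from (R)-propylene oxide) adds to a C1 ketone chelated by the C5 alkoxide.
2. cis-Fused α-methyl-γ-lactone (C7, C11) ⇒ convex-face hydrogenation of a dienyl butenolide; the same step frees the C5 hydroxyl.
3. Butenolide ⇒ 8-oxabicyclo[3.2.1]octene with a propanoate on C7: the ester dienolate expels the bridge oxygen from C9 and the freed C6 alkoxide lactonises. Propanoate from a Pd coupling at a C7 bromide; C10 methyl from exo enolate methylation.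
4. Oxabicycle ⇒ [4+3] cycloaddition of 3-bromofuran with a siloxyallyl cation bearing an (S)-1-phenylethoxy group: the seven-membered carbocycle and the oxygen bridge form in one operation and C5/C6 are set.
5. Ring order: carbocycle and oxygen bridge together, then the lactone ring as the bridge is opened.

Locants C1–C12 in the Why lines are the guaiane numbers of the target: C1 carbinol carbon bearing the acyl chain C2–C4, C5 angelate carbon, C6 lactone O–CH, C7 ring-fusion CH, C8/C9 ring CH2, C10 CH(CH3), C11 lactone CH(CH3), C12 lactone C=O.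

Assumption: the (S)-1-phenylethyl group steers the cycloaddition to the enantiomeric series drawn; if the sense of induction is opposite, (R)-1-phenylethanol is used and nothing else changes, since the auxiliary carbon leaves as ethylbenzene later.

**Route**

Step 1
Reactants: 1 1,1-dimethoxypropan-2-one; 2 (S)-1-phenylethanol
Product: 3 1-methoxy-1-[(1S)-1-phenylethoxy]propan-2-one
Conditions: pyridinium p-toluenesulfonate (cat.), cyclohexane, 80 °C, MeOH distilled off
Reagents that add atoms: none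
Why: Acid-catalysed transacetalisation driven by removal of methanol exchanges one methoxy group for the chiral alkoxy group; the acetal carbon forms as both epimers, which does not matter because it is ionised in step 3.

Step 2
Reactants: 3 1-methoxy-1-[(1S)-1-phenylethoxy]propan-2-one
Product: 4 trimethyl({3-methoxy-3-[(1S)-1-phenylethoxy]prop-1-en-2-yl}oxy)silane
Conditions: Me3SiOTf, Et3N, CH2Cl2, 0 °C
Reagents that add atoms: trimethylsilyl trifluoromethanesulfonate, C[Si](C)(C)OS(=O)(=O)C(F)(F)F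
Why: Soft enolisation (silyl enol ether formation) on the CH3 side of the ketone gives the 2-siloxyallyl acetal, the latent oxyallyl cation; no stereocentre is made.

Step 3
Reactants: 4 trimethyl({3-methoxy-3-[(1S)-1-phenylethoxy]prop-1-en-2-yl}oxy)silane; 5 3-bromofuran
Product: 7 (1S,2S,5R)-7-bromo-2-[(1S)-1-phenylethoxy]-8-oxabicyclo[3.2.1]oct-6-en-3-one, via siloxyallyl cation 6 (not isolated)
Conditions: Me3SiOTf (0.1 equiv), 5 (3 equiv, excess recovered), CH2Cl2, −95 to −78 °C; then Et3N, rt
Reagents that add atoms: none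
Why: Proposed new method: Me3SiOTf ionises the acetal (loss of MeOSiMe3) to the alkoxy siloxyallyl cation, whose oxocarbenium carbon (future C5) bonds first to C2 of 3-bromofuran, the α-position activated by the neighbouring bromine as in electrophilic substitution of 3-halofurans, and the enol ether terminus (future C10) then closes onto the other furan α-carbon (future C9), so the seven-membered carbocycle and the oxygen bridge form together in a [4+3] cycloaddition with Br on C7; the 1-phenylethyl group shields one face of the cation and the alkoxy group ends equatorial, anti to the O bridge (any axial epimer is equilibrated by the Et3N work-up), which sets C5 (S) and C6 (S) with the trans C5–O/C6–O relationship; closest known reaction: the auxiliary-controlled low-temperature [4+3] cycloaddition of this cation type with furan itself.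

Step 4
Reactants: 7 (1S,2S,5R)-7-bromo-2-[(1S)-1-phenylethoxy]-8-oxabicyclo[3.2.1]oct-6-en-3-one
Product: 8 (1R,2S,4S,5S)-6-bromo-2-methyl-4-[(1S)-1-phenylethoxy]-8-oxabicyclo[3.2.1]oct-6-en-3-one
Conditions: LiN(i-Pr)2, THF, −78 °C; MeI, −78 to −40 °C
Reagents that add atoms: iodomethane, CI
Why: Kinetic enolate alkylation: the base removes the exo (axial) proton of the unsubstituted α-CH2 (C10) rather than the hindered α-alkoxy methine, and iodomethane attacks the exo face, syn to the oxygen bridge, because the bromoalkene bridge blocks the endo face, so C10 carries an axial methyl cis to the C6 oxygen as in the target.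

Step 5
Reactants: 8 (1R,2S,4S,5S)-6-bromo-2-methyl-4-[(1S)-1-phenylethoxy]-8-oxabicyclo[3.2.1]oct-6-en-3-ol precursor ketone (compound 8 as named in step 4)
Product: 9 (1R,2R,3R,4R,5S)-6-bromo-2-methyl-4-[(1S)-1-phenylethoxy]-8-oxabicyclo[3.2.1]oct-6-en-3-ol
Conditions: LiBH(s-Bu)3, THF, −78 °C; then H2O
Reagents that add atoms: none
Why: Borohydride reduction from the exo face gives the axial alcohol and masks the carbonyl, so no ketone enolate can form in step 7 and C5 and C10 cannot epimerise; the carbinol centre is removed again in step 8, so either epimer would serve.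

Step 6
Reactants: 9 (1R,2R,3R,4R,5S)-6-bromo-2-methyl-4-[(1S)-1-phenylethoxy]-8-oxabicyclo[3.2.1]oct-6-en-3-ol; 10 methyl 2-bromopropanoate
Product: 12 methyl 2-[(1S,2R,3R,4R,5R)-3-hydroxy-2-methyl-4-[(1S)-1-phenylethoxy]-8-oxabicyclo[3.2.1]oct-6-en-6-yl]propanoate, via zinc enolate 11 (not isolated)
Conditions: 10, Zn dust (Me3SiCl-activated), THF, rt; then 9, Pd(dba)2 (5 mol %), P(t-Bu)3 (5 mol %), THF, 40 °C (2.5 equiv of 11)
Reagents that add atoms: none
Why: Negishi-type α-alkenylation of a Reformatsky reagent (oxidative addition of the alkenyl bromide to zerovalent palladium, transmetalation from zinc, reductive elimination) puts the propanoate on C7 without strong base; C11 forms as both epimers, which does not matter because it becomes sp2 in step 7.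

Step 7
Reactants: 12 methyl 2-[(1S,2R,3R,4R,5R)-3-hydroxy-2-methyl-4-[(1S)-1-phenylethoxy]-8-oxabicyclo[3.2.1]oct-6-en-6-yl]propanoate
Product: 14 (6S,7R,8R,8aR)-7-hydroxy-3,6-dimethyl-8-[(1S)-1-phenylethoxy]-6,7,8,8a-tetrahydro-2H-cyclohepta[b]furan-2-one, via ring-opened dilithium dialkoxide 13 (not isolated)
Conditions: LiN(i-Pr)2 (2.2 equiv), THF, −78 to −10 °C; AcOH quench
Reagents that add atoms: none
Why: Proposed new method: after the hydroxyl, the base deprotonates C11 to the ester dienolate, which can expel only the bridge oxygen on C9 (the carbon attached to its γ-position) in a vinylogous E1cB (retro-oxa-Michael) opening that creates C7=C11 and C8=C9, and the freed C6 alkoxide closes onto the (Z)-ester to give the butenolide, the reversible opening letting any E isomer return until lactonisation, the only irreversible event, has drained it; C6 keeps its configuration and no new stereocentre forms; closest known reactions: base-induced β-elimination openings of 8-oxabicyclo[3.2.1]oct-6-en-3-one enolates and syn SN2′ openings of oxabicyclic ethers.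

Step 8
Reactants: 14 (6S,7R,8R,8aR)-7-hydroxy-3,6-dimethyl-8-[(1S)-1-phenylethoxy]-6,7,8,8a-tetrahydro-2H-cyclohepta[b]furan-2-one
Product: 15 (6S,8S,8aR)-3,6-dimethyl-8-[(1S)-1-phenylethoxy]-8,8a-dihydro-2H-cyclohepta[b]furan-2,7(6H)-dione
Conditions: Dess–Martin periodinane, NaHCO3, CH2Cl2, 0 °C
Reagents that add atoms: none
Why: Dess–Martin oxidation regenerates the C1 ketone under buffered, non-basic conditions in which the β,γ-unsaturated ketone does not move into conjugation and C5 and C10 are not epimerised; the product is used at once.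

Step 9
Reactants: 15 (6S,8S,8aR)-3,6-dimethyl-8-[(1S)-1-phenylethoxy]-8,8a-dihydro-2H-cyclohepta[b]furan-2,7(6H)-dione
Product: 16 (3R,3aS,6S,8S,8aR)-8-hydroxy-3,6-dimethyloctahydro-2H-cyclohepta[b]furan-2,7-dione
Conditions: H2 (4 bar), Pd/C, EtOAc, rt
Reagents that add atoms: none
Why: Heterogeneous syn hydrogenation saturates C8=C9 and adds H2 to the tetrasubstituted butenolide C7=C11 from its convex face (the face of H6, away from the carbocycle that lies under the lactone plane), which sets C7 (S) and C11 (R) as the all-cis H6/H7/H11 array with cis ring fusion and the methyl on the concave side, and the benzylic ether is hydrogenolysed to free the C5 hydroxyl.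

Step 10
Reactants: 17 1,3-dithiane; 18 (R)-2-methyloxirane
Product: 21 2-[(2R)-2-(triethylsilyloxy)propyl]-1,3-dithiane, via 2-lithio-1,3-dithiane 19 (not isolated), via lithium alkoxide 20 (not isolated)
Conditions: n-BuLi, THF, −30 °C; 18, −30 to 0 °C; Et3SiCl, 0 °C to rt
Reagents that add atoms: chlorotriethylsilane, CC[Si](Cl)(CC)CC
Why: Corey–Seebach umpolung: the lithiated dithiane opens the epoxide at its CH2 terminus (SN2), so the (R) carbinol centre is carried over untouched as the future C4, and the alkoxide is silylated in the same flask.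

Step 11
Reactants: 21 2-[(2R)-2-(triethylsilyloxy)propyl]-1,3-dithiane; 16 (3R,3aS,6S,8S,8aR)-8-hydroxy-3,6-dimethyloctahydro-2H-cyclohepta[b]furan-2,7-dione
Product: 23 (3R,3aS,6S,7S,8S,8aR)-7,8-dihydroxy-3,6-dimethyl-7-{2-[(2R)-2-(triethylsilyloxy)propyl]-1,3-dithian-2-yl}octahydro-2H-cyclohepta[b]furan-2-one, via lithiated dithiane 22 (not isolated)
Conditions: 21 (2.3 equiv), t-BuLi, THF, −78 °C; then 16, −78 to −40 °C; then H2O
Reagents that add atoms: none
Why: 1,2-Addition of an acyl anion equivalent: the first equivalent turns the C5 hydroxyl into a lithium alkoxide that chelates the carbonyl oxygen and lies in its plane, and the nucleophile then enters anti to the pseudoaxial C10 methyl on the convex face of the cis-fused bicycle, which places the acyl carbon cis to O5 and the new tertiary hydroxyl trans to it, C1 (S); the ketone reacts before the lactone, and cold protonation of any lactone enolate returns H11 to the convex face.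

Step 12
Reactants: 23 (3R,3aS,6S,7S,8S,8aR)-7,8-dihydroxy-3,6-dimethyl-7-{2-[(2R)-2-(triethylsilyloxy)propyl]-1,3-dithian-2-yl}octahydro-2H-cyclohepta[b]furan-2-one; 24 angelic acid
Product: 26 (3R,3aS,6S,7S,8S,8aR)-7-hydroxy-3,6-dimethyl-2-oxo-7-{2-[(2R)-2-(triethylsilyloxy)propyl]-1,3-dithian-2-yl}octahydro-2H-cyclohepta[b]furan-8-yl (2Z)-2-methylbut-2-enoate, via mixed anhydride 25 (not isolated)
Conditions: 2,4,6-trichlorobenzoyl chloride, Et3N, toluene, rt; then 23, 80 °C
Reagents that add atoms: none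
Why: Yamaguchi-type acylation through the mixed anhydride: only the secondary C5 hydroxyl reacts (C1–OH is tertiary, the C4 oxygen is silylated), and leaving out a nucleophilic catalyst keeps the (Z)-angelate from isomerising to the tiglate; no stereocentre is touched.

Step 13
Reactants: 26 (3R,3aS,6S,7S,8S,8aR)-7-hydroxy-3,6-dimethyl-2-oxo-7-{2-[(2R)-2-(triethylsilyloxy)propyl]-1,3-dithian-2-yl}octahydro-2H-cyclohepta[b]furan-8-yl (2Z)-2-methylbut-2-enoate
Product: 27 (3R,3aS,6S,7S,8S,8aR)-7-hydroxy-7-[(3R)-3-hydroxybutanoyl]-3,6-dimethyl-2-oxooctahydro-2H-cyclohepta[b]furan-8-yl (2Z)-2-methylbut-2-enoate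
Conditions: PhI(OCOCF3)2, MeCN/H2O 9:1, 0 °C; then CF3CO2H (5 vol %), rt
Reagents that add atoms: water, O
Why: Oxidative hydrolysis of the dithioacetal by the hypervalent iodine reagent unveils the C2 ketone and the trifluoroacetic acid present cleaves the triethylsilyl ether, so the β-hydroxy ketone is released without base (no retro-aldol, acyl migration or angelate isomerisation); no stereocentre is touched.

**Compound list**

1 | 1,1-dimethoxypropan-2-one | CC(=O)C(OC)OC | starting material
2 | (S)-1-phenylethanol | C[C@H](O)c1ccccc1 | starting material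
3 | 1-methoxy-1-[(1S)-1-phenylethoxy]propan-2-one (both epimers at the acetal carbon) | CC(=O)C(OC)O[C@@H](C)c1ccccc1 | intermediate
4 | trimethyl({3-methoxy-3-[(1S)-1-phenylethoxy]prop-1-en-2-yl}oxy)silane | C=C(O[Si](C)(C)C)C(OC)O[C@@H](C)c1ccccc1 | intermediate
5 | 3-bromofuran | Brc1ccoc1 | starting material
6 | 1-[(1S)-1-phenylethoxy]-2-(trimethylsilyloxy)allyl cation, triflate | C=C(O[Si](C)(C)C)C=[O+][C@@H](C)c1ccccc1.[O-]S(=O)(=O)C(F)(F)F | intermediate
7 | (1S,2S,5R)-7-bromo-2-[(1S)-1-phenylethoxy]-8-oxabicyclo[3.2.1]oct-6-en-3-one (alkoxy equatorial, anti to the O bridge) | O=C1[C@@H](O[C@@H](C)c2ccccc2)[C@@H]3O[C@H](C1)C=C3Br | intermediate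
8 | (1R,2S,4S,5S)-6-bromo-2-methyl-4-[(1S)-1-phenylethoxy]-8-oxabicyclo[3.2.1]oct-6-en-3-one (methyl axial, syn to the O bridge) | O=C1[C@@H](O[C@@H](C)c2ccccc2)[C@@H]3O[C@H]([C@@H]1C)C=C3Br | intermediate
9 | (1R,2R,3R,4R,5S)-6-bromo-2-methyl-4-[(1S)-1-phenylethoxy]-8-oxabicyclo[3.2.1]oct-6-en-3-ol (hydroxyl axial) | O[C@H]1[C@@H](O[C@@H](C)c2ccccc2)[C@@H]3O[C@H]([C@@H]1C)C=C3Br | intermediate
10 | methyl 2-bromopropanoate (racemic) | CC(Br)C(=O)OC | starting material
11 | bromo(1-methoxy-1-oxopropan-2-yl)zinc | CC([Zn]Br)C(=O)OC | intermediate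
12 | methyl 2-[(1S,2R,3R,4R,5R)-3-hydroxy-2-methyl-4-[(1S)-1-phenylethoxy]-8-oxabicyclo[3.2.1]oct-6-en-6-yl]propanoate (both epimers at the propanoate C2) | O[C@H]1[C@@H](O[C@@H](C)c2ccccc2)[C@@H]3O[C@H]([C@@H]1C)C=C3C(C)C(=O)OC | intermediate
13 | dilithium dialkoxide of methyl (2Z)-2-[(2R,3R,4R,5S)-2,4-dihydroxy-5-methyl-3-[(1S)-1-phenylethoxy]cyclohept-6-en-1-ylidene]propanoate | [Li]O[C@H]1[C@@H](O[C@@H](C)c2ccccc2)[C@H](O[Li])/C(=C(/C)C(=O)OC)C=C[C@@H]1C | intermediate
14 | (6S,7R,8R,8aR)-7-hydroxy-3,6-dimethyl-8-[(1S)-1-phenylethoxy]-6,7,8,8a-tetrahydro-2H-cyclohepta[b]furan-2-one | O[C@H]1[C@@H](O[C@@H](C)c2ccccc2)[C@@H]3OC(=O)C(C)=C3C=C[C@@H]1C | intermediate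
15 | (6S,8S,8aR)-3,6-dimethyl-8-[(1S)-1-phenylethoxy]-8,8a-dihydro-2H-cyclohepta[b]furan-2,7(6H)-dione | O=C1[C@@H](O[C@@H](C)c2ccccc2)[C@@H]3OC(=O)C(C)=C3C=C[C@@H]1C | intermediate
16 | (3R,3aS,6S,8S,8aR)-8-hydroxy-3,6-dimethyloctahydro-2H-cyclohepta[b]furan-2,7-dione | O=C1[C@@H](O)[C@@H]2OC(=O)[C@H](C)[C@@H]2CC[C@@H]1C | intermediate
17 | 1,3-dithiane | C1CSCSC1 | starting material
18 | (R)-2-methyloxirane | C[C@@H]1CO1 | starting material
19 | 2-lithio-1,3-dithiane | [Li]C1SCCCS1 | intermediate
20 | lithium (2R)-1-(1,3-dithian-2-yl)propan-2-olate | C[C@@H](O[Li])CC1SCCCS1 | intermediate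
21 | 2-[(2R)-2-(triethylsilyloxy)propyl]-1,3-dithiane | C[C@@H](O[Si](CC)(CC)CC)CC1SCCCS1 | intermediate
22 | 2-lithio-2-[(2R)-2-(triethylsilyloxy)propyl]-1,3-dithiane | C[C@@H](O[Si](CC)(CC)CC)CC1([Li])SCCCS1 | intermediate
23 | (3R,3aS,6S,7S,8S,8aR)-7,8-dihydroxy-3,6-dimethyl-7-{2-[(2R)-2-(triethylsilyloxy)propyl]-1,3-dithian-2-yl}octahydro-2H-cyclohepta[b]furan-2-one | O[C@H]1[C@@H]2OC(=O)[C@H](C)[C@@H]2CC[C@H](C)[C@@]1(O)C3(C[C@@H](C)O[Si](CC)(CC)CC)SCCCS3 | intermediate
24 | angelic acid, (2Z)-2-methylbut-2-enoic acid | C/C=C(/C)C(=O)O | starting material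
25 | (2Z)-2-methylbut-2-enoic 2,4,6-trichlorobenzoic anhydride | C/C=C(/C)C(=O)OC(=O)c1c(Cl)cc(Cl)cc1Cl | intermediate
26 | (3R,3aS,6S,7S,8S,8aR)-7-hydroxy-3,6-dimethyl-2-oxo-7-{2-[(2R)-2-(triethylsilyloxy)propyl]-1,3-dithian-2-yl}octahydro-2H-cyclohepta[b]furan-8-yl (2Z)-2-methylbut-2-enoate | C/C=C(/C)C(=O)O[C@H]1[C@@H]2OC(=O)[C@H](C)[C@@H]2CC[C@H](C)[C@@]1(O)C3(C[C@@H](C)O[Si](CC)(CC)CC)SCCCS3 | intermediate
27 | (3R,3aS,6S,7S,8S,8aR)-7-hydroxy-7-[(3R)-3-hydroxybutanoyl]-3,6-dimethyl-2-oxooctahydro-2H-cyclohepta[b]furan-8-yl (2Z)-2-methylbut-2-enoate (CNP0321985.1) | C/C=C(/C)C(=O)O[C@H]1[C@@H]2OC(=O)[C@H](C)[C@@H]2CC[C@H](C)[C@@]1(O)C(=O)C[C@@H](C)O | target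

**Step count and risk**

Total: 13 steps. Longest linear sequence: 12 steps (steps 1–9, 11, 12, 13).

Most likely to fail, step 3: 3-bromofuran is a deactivated diene and the head-to-head orientation is a prediction. The fallback exchanges the order of coupling and cycloaddition and sets out from 5 and 4. Compound 5 is coupled with zinc enolate 11 (conditions of step 6) to methyl 2-(furan-3-yl)propanoate F1, a far more nucleophilic 3-alkylfuran that reacts at C2. The [4+3] cycloaddition of F1 with 4 (conditions of step 3) gives methyl 2-[(1R,4S,5R)-3-oxo-4-[(1S)-1-phenylethoxy]-8-oxabicyclo[3.2.1]oct-6-en-6-yl]propanoate F2. Enolate methylation as in step 4 gives methyl 2-[(1S,2S,4S,5R)-2-methyl-3-oxo-4-[(1S)-1-phenylethoxy]-8-oxabicyclo[3.2.1]oct-6-en-6-yl]propanoate F3, and LiBH(s-Bu)3 reduction of F3 comes back to the route at 12.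

Most likely to fail, step 7: the opening may stop at the ring-opened stage or give the E alkylidene ester, which cannot lactonise. The fallback sets out from 12: a cold quench gives methyl (2E)-2-[(2R,3R,4R,5S)-2,4-dihydroxy-5-methyl-3-[(1S)-1-phenylethoxy]cyclohept-6-en-1-ylidene]propanoate F4. Sensitised E/Z photoisomerisation of F4 (benzophenone, 350 nm, MeCN, trace pyridinium p-toluenesulfonate) feeds the Z isomer into spontaneous lactonisation and comes back to the route at 14.

Most likely to fail, step 11: the hindered 2-alkyl-2-lithiodithiane may enolise 16 instead of adding, or add from the wrong face. The fallback builds the chain in smaller pieces and sets out from 16. 1-Ethoxyvinyllithium (ethyl vinyl ether, t-BuLi; CeCl3 if needed), a small sp2 acyl anion equivalent, adds under the same chelation control to give (3R,3aS,6S,7S,8S,8aR)-7-(1-ethoxyethenyl)-7,8-dihydroxy-3,6-dimethyloctahydro-2H-cyclohepta[b]furan-2-one F5. Dilute acid converts F5 into (3R,3aS,6S,7S,8S,8aR)-7-acetyl-7,8-dihydroxy-3,6-dimethyloctahydro-2H-cyclohepta[b]furan-2-one F6. Acylation with 25 as in step 12 gives (3R,3aS,6S,7S,8S,8aR)-7-acetyl-7-hydroxy-3,6-dimethyl-2-oxooctahydro-2H-cyclohepta[b]furan-8-yl (2Z)-2-methylbut-2-enoate F7. A boron aldol reaction of F7 with acetaldehyde (matched enantiomer of B-chlorodiisopinocampheylborane, Et3N, −78 °C) sets C4 and comes back to the route at 27.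

Further compounds
F1 | step 3 | methyl 2-(furan-3-yl)propanoate (racemic) | CC(C(=O)OC)c1ccoc1
F2 | step 3 | methyl 2-[(1R,4S,5R)-3-oxo-4-[(1S)-1-phenylethoxy]-8-oxabicyclo[3.2.1]oct-6-en-6-yl]propanoate | O=C1[C@@H](O[C@@H](C)c2ccccc2)[C@@H]3O[C@H](C1)C=C3C(C)C(=O)OC
F3 | step 3 | methyl 2-[(1S,2S,4S,5R)-2-methyl-3-oxo-4-[(1S)-1-phenylethoxy]-8-oxabicyclo[3.2.1]oct-6-en-6-yl]propanoate | O=C1[C@@H](O[C@@H](C)c2ccccc2)[C@@H]3O[C@H]([C@@H]1C)C=C3C(C)C(=O)OC
F4 | step 7 | methyl (2E)-2-[(2R,3R,4R,5S)-2,4-dihydroxy-5-methyl-3-[(1S)-1-phenylethoxy]cyclohept-6-en-1-ylidene]propanoate | O[C@H]1[C@@H](O[C@@H](C)c2ccccc2)[C@H](O)/C(=C(\C)C(=O)OC)C=C[C@@H]1C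
F5 | step 11 | (3R,3aS,6S,7S,8S,8aR)-7-(1-ethoxyethenyl)-7,8-dihydroxy-3,6-dimethyloctahydro-2H-cyclohepta[b]furan-2-one | O[C@H]1[C@@H]2OC(=O)[C@H](C)[C@@H]2CC[C@H](C)[C@@]1(O)C(=C)OCC
F6 | step 11 | (3R,3aS,6S,7S,8S,8aR)-7-acetyl-7,8-dihydroxy-3,6-dimethyloctahydro-2H-cyclohepta[b]furan-2-one | O[C@H]1[C@@H]2OC(=O)[C@H](C)[C@@H]2CC[C@H](C)[C@@]1(O)C(C)=O
F7 | step 11 | (3R,3aS,6S,7S,8S,8aR)-7-acetyl-7-hydroxy-3,6-dimethyl-2-oxooctahydro-2H-cyclohepta[b]furan-8-yl (2Z)-2-methylbut-2-enoate | C/C=C(/C)C(=O)O[C@H]1[C@@H]2OC(=O)[C@H](C)[C@@H]2CC[C@H](C)[C@@]1(O)C(C)=O
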